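**Plan**
- The 2-aryl-2,3-dihydrobenzofuran with a one-carbon group on C3 is read as a flavanone (2-arylchroman-4-one) whose carbonyl carbon C4 has been pushed out of the ring. O1, C2 and ring A are shared, and the target's C3–C3a bond is the one made when ring-A carbon C4a moves from C4 to C3.
- Cuts, in retrosynthetic order: the aryl–CH= bond of the acrylic acid at C5 (Heck), the C3–C3a bond (reverse Wolff contraction to a 3-diazoflavanone), the C2–aryl bond (conjugate addition to a chromone), and the chromone C2 carbon (amide acetal on an o-hydroxyacetophenone).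
- Forward: ring A is there from the start. The pyranone ring is closed first, the syringyl unit is added at C2, the diazo group is placed on C3, the pyranone is contracted to the dihydrofuran, and the side chain is attached last.
- Stereochemistry: C2 comes from a chiral bisphosphine–rhodium catalyst in the 1,4-addition; C3 is set trans to the C2 aryl group by base equilibration of the ester; the E alkene comes from the Heck reaction.
- The phenol is carried as a MOM ether, so its removal needs neither hydrogen (alkene) nor a strong Lewis acid (benzylic C2–O bond).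

Key step: step 7

Remark: the (S)-configured biaryl bisphosphine is assumed to deliver the aryl group to the face of chromone C2 that gives 2S, by analogy with its sense on cyclic enones. The first batch is checked by chiral HPLC, and the (R)-ligand is used instead if the sense is opposite.

**Route**

Step 1
Reactants: 1 2'-hydroxy-3'-methoxyacetophenone
Product: 2 bromoketone 1-(5-bromo-2-hydroxy-3-methoxyphenyl)ethan-1-one
Conditions: NBS (1.05 equiv), MeCN, 0 °C to rt
Reagents that add atoms: N-bromosuccinimide O=C1CCC(=O)N1Br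
Why: Electrophilic aromatic bromination, in which the free phenol directs to its para position (C5, also meta to the acetyl group) while the ortho positions are blocked, so one regioisomer is expected.

Step 2
Reactants: 2 bromoketone 1-(5-bromo-2-hydroxy-3-methoxyphenyl)ethan-1-one
Product: 4 chromone 6-bromo-8-methoxy-4H-chromen-4-one, via enaminone 3 (not isolated)
Conditions: Me2NCH(OMe)2, toluene, 100 °C; concentrate; conc. aq HCl, CH2Cl2, 40 °C
Reagents that add atoms: N,N-dimethylformamide dimethyl acetal COC(OC)N(C)C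
Why: Condensation of the methyl ketone with the amide acetal gives the vinylogous amide, and acid then drives addition of the phenol to its β-carbon with loss of dimethylamine, the standard chromone synthesis from 2'-hydroxyacetophenones.

Step 3
Reactants: 5 4-bromo-2,6-dimethoxyphenol
Product: 6 MOM ether 5-bromo-1,3-dimethoxy-2-(methoxymethoxy)benzene
Conditions: NaH, MOMCl, DMF, 0 °C to rt
Reagents that add atoms: chloromethyl methyl ether COCCl
Why: Williamson-type O-alkylation of the sodium phenoxide with an α-chloro ether, giving an acetal that tolerates organolithium, amide base, light, hydride and palladium and leaves with dilute acid.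

Step 4
Reactants: 6 MOM ether 5-bromo-1,3-dimethoxy-2-(methoxymethoxy)benzene
Product: 9 boronic acid [3,5-dimethoxy-4-(methoxymethoxy)phenyl]boronic acid, via aryllithium 7 (not isolated), via lithium triisopropoxyborate 8 (not isolated)
Conditions: n-BuLi, THF, −78 °C; B(Oi-Pr)3, −78 °C to rt; aq AcOH to pH 5–6
Reagents that add atoms: n-butyllithium [Li]CCCC (lithium, present only in 7 and 8); triisopropyl borate CC(C)OB(OC(C)C)OC(C)C; water O
Why: Bromine–lithium exchange at −78 °C is faster than any other pathway, and borate trapping followed by mildly acidic hydrolysis gives the boronic acid without loss of the MOM acetal.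

Step 5
Reactants: 4 chromone 6-bromo-8-methoxy-4H-chromen-4-one; 9 boronic acid [3,5-dimethoxy-4-(methoxymethoxy)phenyl]boronic acid (2 equiv)
Product: 10 flavanone (2S)-6-bromo-2-[3,5-dimethoxy-4-(methoxymethoxy)phenyl]-8-methoxy-2,3-dihydro-4H-chromen-4-one
Conditions: [Rh(OH)(cod)]2 (2.5 mol%), (S)-MeO-F12-BIPHEP [(S)-(6,6'-dimethoxybiphenyl-2,2'-diyl)bis(bis(3,4,5-trifluorophenyl)phosphine)] (5.5 mol%), toluene/H2O, 30 °C
Reagents that add atoms: none
Why: Hayashi–Miyaura asymmetric 1,4-addition, in which the aryl group on monovalent rhodium inserts the chromone C2=C3 bond on the face chosen by the chiral bisphosphine (sets 2S) and water releases the ketone; the electron-poor ligand allows a temperature at which the flavanone should not ring-open, and the aryl bromide is inert to the catalyst.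

Step 6
Reactants: 10 flavanone (2S)-6-bromo-2-[3,5-dimethoxy-4-(methoxymethoxy)phenyl]-8-methoxy-2,3-dihydro-4H-chromen-4-one
Product: 13 diazo ketone (2R)-6-bromo-3-diazo-2-[3,5-dimethoxy-4-(methoxymethoxy)phenyl]-8-methoxy-2,3-dihydro-4H-chromen-4-one, via lithium enolate 11 (not isolated), via trifluoroacetyl ketone 12 (not isolated)
Conditions: LiN(SiMe3)2, THF, −78 °C; CF3CO2CH2CF3, −78 °C; cold 1 M HCl work-up; then 4-AcNHC6H4SO2N3, Et3N, H2O (1 equiv), MeCN, 0 °C to rt
Reagents that add atoms: 4-acetamidobenzenesulfonyl azide CC(=O)Nc1ccc(cc1)S(=O)(=O)N=[N+]=[N-]; 2,2,2-trifluoroethyl trifluoroacetate O=C(OCC(F)(F)F)C(F)(F)F (CF3CO group, present only in 12); lithium bis(trimethylsilyl)amide [Li+].C[Si](C)(C)[N-][Si](C)(C)C (lithium, present only in 11)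
Why: Detrifluoroacetylative diazo transfer, in which the kinetic enolate is C-acylated at −78 °C before it can ring-open and the activated 1,3-dicarbonyl then takes the diazo group from the sulfonyl azide with loss of the trifluoroacetyl group; C2 keeps its spatial arrangement, the descriptor changing to R only because the diazo carbon outranks the aryl group.

Step 7
Reactants: 13 diazo ketone (2R)-6-bromo-3-diazo-2-[3,5-dimethoxy-4-(methoxymethoxy)phenyl]-8-methoxy-2,3-dihydro-4H-chromen-4-one
Product: 16 trans ester methyl (2S,3S)-5-bromo-2-[3,5-dimethoxy-4-(methoxymethoxy)phenyl]-7-methoxy-2,3-dihydro-1-benzofuran-3-carboxylate, via ketene 14 (not isolated), via cis ester 15 (not isolated)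
Conditions: hν (365 nm), degassed MeOH, 10 °C; then NaOMe (0.2 equiv), MeOH, 25–40 °C; AcOH quench
Reagents that add atoms: methanol CO
Why: Excitation of the s-Z-locked cyclic diazo ketone expels N2 in concert with a 1,2-shift of ring-A carbon C4a from the carbonyl carbon C4 to C3, which makes the target's C3–C3a bond and leaves C4 as the exocyclic ketene carbon of 14; methanol adds to the ketene and the ester enol is protonated at C3. The closest known reaction type is the photochemical Wolff ring contraction of benzo-fused cyclic 2-diazo ketones in an alcohol (2-diazo-1-tetralone to methyl indane-1-carboxylate). The dihydrofuran ring is closed by ring contraction, that is by the 1,2-aryl shift inside the existing pyranone ring, not by an exo or endo cyclisation of an open chain. The new stereocentre C3 is first set kinetically by protonation anti to the 2-aryl group (mainly cis ester 15) and then put under thermodynamic control by NaOMe, where the fixed C2 aryl group forces the ester to the opposite face (trans, 2S,3S, the arrangement of the target); C2 has no acidic hydrogen and is carried through. The step needs rearrangement to beat carbene chemistry (1,2-hydride shift from C2 to the flavone, shift of the C2 aryl group, O–H insertion into methanol); the ring-enforced s-Z geometry and direct irradiation without sensitiser or metal secure this, and 365 nm light leaves the aryl bromide untouched.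

Step 8
Reactants: 16 trans ester methyl (2S,3S)-5-bromo-2-[3,5-dimethoxy-4-(methoxymethoxy)phenyl]-7-methoxy-2,3-dihydro-1-benzofuran-3-carboxylate
Product: 17 alcohol [(2S,3R)-5-bromo-2-[3,5-dimethoxy-4-(methoxymethoxy)phenyl]-7-methoxy-2,3-dihydro-1-benzofuran-3-yl]methanol
Conditions: i-Bu2AlH (3 equiv), CH2Cl2, −78 to 0 °C; aq KNaC4H4O6
Reagents that add atoms: none
Why: Ester reduction by a non-basic aluminium hydride that leaves the aryl bromide and the MOM acetal alone; C3 is no longer epimerisable afterwards, and its descriptor becomes R only because CH2OH ranks below C2.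

Step 9
Reactants: 17 alcohol [(2S,3R)-5-bromo-2-[3,5-dimethoxy-4-(methoxymethoxy)phenyl]-7-methoxy-2,3-dihydro-1-benzofuran-3-yl]methanol; 18 methyl acrylate (3 equiv)
Product: 19 cinnamate methyl (2E)-3-[(2S,3R)-2-[3,5-dimethoxy-4-(methoxymethoxy)phenyl]-3-(hydroxymethyl)-7-methoxy-2,3-dihydro-1-benzofuran-5-yl]prop-2-enoate
Conditions: Pd(OAc)2 (5 mol%), P(o-tol)3 (12 mol%), Et3N, DMF, 100 °C
Reagents that add atoms: none
Why: Mizoroki–Heck reaction, in which zerovalent palladium adds to the aryl bromide, the acrylate inserts syn and syn β-hydride elimination gives the E alkene; the free primary alcohol is tolerated.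

Step 10
Reactants: 19 cinnamate methyl (2E)-3-[(2S,3R)-2-[3,5-dimethoxy-4-(methoxymethoxy)phenyl]-3-(hydroxymethyl)-7-methoxy-2,3-dihydro-1-benzofuran-5-yl]prop-2-enoate
Product: 20 phenol ester methyl (2E)-3-[(2S,3R)-2-(4-hydroxy-3,5-dimethoxyphenyl)-3-(hydroxymethyl)-7-methoxy-2,3-dihydro-1-benzofuran-5-yl]prop-2-enoate
Conditions: HCl (1 M in MeOH), 25–40 °C
Reagents that add atoms: none
Why: Acid-catalysed acetal exchange with methanol removes the MOM group, the methyl ester is degenerate in this medium, and because C3 is fixed any reversible ionisation of the benzylic C2–O bond can only return the more stable trans ring.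

Step 11
Reactants: 20 phenol ester methyl (2E)-3-[(2S,3R)-2-(4-hydroxy-3,5-dimethoxyphenyl)-3-(hydroxymethyl)-7-methoxy-2,3-dihydro-1-benzofuran-5-yl]prop-2-enoate
Product: 21 target (2E)-3-[(2S,3R)-2-(4-hydroxy-3,5-dimethoxyphenyl)-3-(hydroxymethyl)-7-methoxy-2,3-dihydro-1-benzofuran-5-yl]prop-2-enoic acid
Conditions: LiOH, THF/H2O, rt; then 1 M HCl to pH 2–3
Reagents that add atoms: lithium hydroxide [Li+].[OH-] (hydroxide oxygen of the acid)
Why: Saponification of the conjugated methyl ester at room temperature, where neither stereocentre nor the E alkene is at risk, followed by acidification to the free acid.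

**Compound list**

1 | 2'-hydroxy-3'-methoxyacetophenone | COc1cccc(C(C)=O)c1O | starting material
2 | 1-(5-bromo-2-hydroxy-3-methoxyphenyl)ethan-1-one | COc1cc(Br)cc(C(C)=O)c1O | intermediate
3 | (E)-1-(5-bromo-2-hydroxy-3-methoxyphenyl)-3-(dimethylamino)prop-2-en-1-one | COc1cc(Br)cc(C(=O)/C=C/N(C)C)c1O | intermediate
4 | 6-bromo-8-methoxy-4H-chromen-4-one | O=c1ccoc2c(OC)cc(Br)cc12 | intermediate
5 | 4-bromo-2,6-dimethoxyphenol | COc1cc(Br)cc(OC)c1O | starting material
6 | 5-bromo-1,3-dimethoxy-2-(methoxymethoxy)benzene | COCOc1c(OC)cc(Br)cc1OC | intermediate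
7 | [3,5-dimethoxy-4-(methoxymethoxy)phenyl]lithium | COCOc1c(OC)cc([Li])cc1OC | intermediate
8 | lithium [3,5-dimethoxy-4-(methoxymethoxy)phenyl]tri(propan-2-yloxy)borate | [Li+].COCOc1c(OC)cc(cc1OC)[B-](OC(C)C)(OC(C)C)OC(C)C | intermediate
9 | [3,5-dimethoxy-4-(methoxymethoxy)phenyl]boronic acid | COCOc1c(OC)cc(B(O)O)cc1OC | intermediate
10 | (2S)-6-bromo-2-[3,5-dimethoxy-4-(methoxymethoxy)phenyl]-8-methoxy-2,3-dihydro-4H-chromen-4-one | COc1cc([C@H]2Oc3c(OC)cc(Br)cc3C(=O)C2)cc(OC)c1OCOC | intermediate
11 | lithium (2S)-6-bromo-2-[3,5-dimethoxy-4-(methoxymethoxy)phenyl]-8-methoxy-2H-chromen-4-olate (enolate of 10) | [Li+].COc1cc([C@H]2Oc3c(OC)cc(Br)cc3C([O-])=C2)cc(OC)c1OCOC | intermediate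
12 | (2S)-6-bromo-2-[3,5-dimethoxy-4-(methoxymethoxy)phenyl]-8-methoxy-3-(trifluoroacetyl)-2,3-dihydro-4H-chromen-4-one (C3 not defined, largely enolised) | COc1cc([C@H]2Oc3c(OC)cc(Br)cc3C(=O)C2C(=O)C(F)(F)F)cc(OC)c1OCOC | intermediate
13 | (2R)-6-bromo-3-diazo-2-[3,5-dimethoxy-4-(methoxymethoxy)phenyl]-8-methoxy-2,3-dihydro-4H-chromen-4-one (C2 arranged as in 10) | COc1cc([C@H]2Oc3c(OC)cc(Br)cc3C(=O)C2=[N+]=[N-])cc(OC)c1OCOC | intermediate
14 | (2R)-5-bromo-2-[3,5-dimethoxy-4-(methoxymethoxy)phenyl]-7-methoxy-3-(oxomethylidene)-2,3-dihydro-1-benzofuran (ketene; C2 arranged as in 10) | COc1cc([C@H]2Oc3c(OC)cc(Br)cc3C2=C=O)cc(OC)c1OCOC | intermediate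
15 | methyl (2S,3R)-5-bromo-2-[3,5-dimethoxy-4-(methoxymethoxy)phenyl]-7-methoxy-2,3-dihydro-1-benzofuran-3-carboxylate (cis) | COc1cc([C@H]2Oc3c(OC)cc(Br)cc3[C@H]2C(=O)OC)cc(OC)c1OCOC | intermediate
16 | methyl (2S,3S)-5-bromo-2-[3,5-dimethoxy-4-(methoxymethoxy)phenyl]-7-methoxy-2,3-dihydro-1-benzofuran-3-carboxylate (trans) | COc1cc([C@H]2Oc3c(OC)cc(Br)cc3[C@@H]2C(=O)OC)cc(OC)c1OCOC | intermediate
17 | [(2S,3R)-5-bromo-2-[3,5-dimethoxy-4-(methoxymethoxy)phenyl]-7-methoxy-2,3-dihydro-1-benzofuran-3-yl]methanol (trans) | COc1cc([C@H]2Oc3c(OC)cc(Br)cc3[C@@H]2CO)cc(OC)c1OCOC | intermediate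
18 | methyl acrylate | C=CC(=O)OC | starting material
19 | methyl (2E)-3-[(2S,3R)-2-[3,5-dimethoxy-4-(methoxymethoxy)phenyl]-3-(hydroxymethyl)-7-methoxy-2,3-dihydro-1-benzofuran-5-yl]prop-2-enoate | COc1cc([C@H]2Oc3c(OC)cc(/C=C/C(=O)OC)cc3[C@@H]2CO)cc(OC)c1OCOC | intermediate
20 | methyl (2E)-3-[(2S,3R)-2-(4-hydroxy-3,5-dimethoxyphenyl)-3-(hydroxymethyl)-7-methoxy-2,3-dihydro-1-benzofuran-5-yl]prop-2-enoate | COc1cc([C@H]2Oc3c(OC)cc(/C=C/C(=O)OC)cc3[C@@H]2CO)cc(OC)c1O | intermediate
21 | (2E)-3-[(2S,3R)-2-(4-hydroxy-3,5-dimethoxyphenyl)-3-(hydroxymethyl)-7-methoxy-2,3-dihydro-1-benzofuran-5-yl]prop-2-enoic acid | COc1cc([C@H]2Oc3c(OC)cc(/C=C/C(=O)O)cc3[C@@H]2CO)cc(OC)c1O | target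

**Count and risks**

Total step count: 11. Longest linear sequence: 9 steps (steps 1, 2, 5, 6, 7, 8, 9, 10, 11 from 1; equally steps 3, 4, 5–11 from 5).

Steps most likely to fail:

Step 7. After loss of nitrogen the excited diazo ketone may follow carbene pathways (hydride shift from C2 to the flavone, shift of the C2 aryl group, O–H insertion into methanol) faster than it rearranges. The fallback makes the C2–C3 bond instead, by asymmetric intramolecular carbene C–H insertion, a known route to 2-aryl-2,3-dihydrobenzofuran-3-carboxylates. It sets out from bromoketone 2. Commercial syringaldehyde (4-hydroxy-3,5-dimethoxybenzaldehyde) is protected with MOMCl/i-Pr2NEt to 3,5-dimethoxy-4-(methoxymethoxy)benzaldehyde F1 and reduced with NaBH4 to [3,5-dimethoxy-4-(methoxymethoxy)phenyl]methanol F2. Mitsunobu etherification of 2 with F2 (PPh3, diisopropyl azodicarboxylate) should give 1-[5-bromo-2-{[3,5-dimethoxy-4-(methoxymethoxy)phenyl]methoxy}-3-methoxyphenyl]ethan-1-one F3. SeO2 in pyridine oxidises the acetyl group to 2-[5-bromo-2-{[3,5-dimethoxy-4-(methoxymethoxy)phenyl]methoxy}-3-methoxyphenyl]-2-oxoacetic acid F4, and MeI/K2CO3 gives its methyl ester, methyl 2-[5-bromo-2-{[3,5-dimethoxy-4-(methoxymethoxy)phenyl]methoxy}-3-methoxyphenyl]-2-oxoacetate F5. Condensation with tosylhydrazide gives the tosylhydrazone of that keto ester F6, and DBU (Bamford–Stevens) gives methyl 2-[5-bromo-2-{[3,5-dimethoxy-4-(methoxymethoxy)phenyl]methoxy}-3-methoxyphenyl]-2-diazoacetate F7. Rh2(S-PTTL)4 (dirhodium tetrakis[N-phthaloyl-(S)-tert-leucinate]) or its enantiomer, whichever leads to the 2S series, in toluene at low temperature inserts the carbene into the benzylic C–H bond. The fallback comes back to the route at cis ester 15, which NaOMe in MeOH equilibrates to 16 as in the second half of step 7.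

Step 6. The lithium enolate may eliminate the ring aryloxide (opening to the chalcone phenoxide, whose re-closure racemises C2) or be acylated on oxygen. The fallback avoids enolates by nitrosating the acid-generated enol and then running a Forster reaction. It sets out from flavanone 10. Isoamyl nitrite with Me3SiCl in CH2Cl2 at −20 °C should give (2R)-6-bromo-3-(hydroxyimino)-2-[3,5-dimethoxy-4-(methoxymethoxy)phenyl]-8-methoxy-2,3-dihydro-4H-chromen-4-one F8, which has no enolisable C3–H. Chloramine made from aqueous NH3 and NaOCl at 0 °C converts the oxime into the diazo group, and the fallback comes back to the route at diazo ketone 13.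

Step 5. Protodeboronation of the electron-rich boronic acid may outrun a slow insertion into the chromone, or the facial selectivity may be insufficient. The fallback builds the flavanone as a racemate and resolves it. It sets out from bromoketone 2. Claisen–Schmidt condensation of 2 with aldehyde F1 (KOH, EtOH) gives (E)-1-(5-bromo-2-hydroxy-3-methoxyphenyl)-3-[3,5-dimethoxy-4-(methoxymethoxy)phenyl]prop-2-en-1-one F9. NaOAc in refluxing EtOH closes it to racemic 6-bromo-2-[3,5-dimethoxy-4-(methoxymethoxy)phenyl]-8-methoxy-2,3-dihydro-4H-chromen-4-one F10. Kinetic resolution by asymmetric transfer hydrogenation (RuCl(p-cymene)(TsDPEN) in the enantiomeric form that reduces the 2R ketone faster, HCO2H/Et3N) should leave the 2S ketone and convert the other enantiomer into (2R,4R)-6-bromo-2-[3,5-dimethoxy-4-(methoxymethoxy)phenyl]-8-methoxy-3,4-dihydro-2H-chromen-4-ol F11, which is separated by chromatography. The fallback comes back to the route at flavanone 10.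

**Further compounds**

F1 | step 7 | 3,5-dimethoxy-4-(methoxymethoxy)benzaldehyde | COCOc1c(OC)cc(C=O)cc1OC
F2 | step 7 | [3,5-dimethoxy-4-(methoxymethoxy)phenyl]methanol | COCOc1c(OC)cc(CO)cc1OC
F3 | step 7 | 1-[5-bromo-2-{[3,5-dimethoxy-4-(methoxymethoxy)phenyl]methoxy}-3-methoxyphenyl]ethan-1-one | COCOc1c(OC)cc(COc2c(OC)cc(Br)cc2C(C)=O)cc1OC
F4 | step 7 | 2-[5-bromo-2-{[3,5-dimethoxy-4-(methoxymethoxy)phenyl]methoxy}-3-methoxyphenyl]-2-oxoacetic acid | COCOc1c(OC)cc(COc2c(OC)cc(Br)cc2C(=O)C(=O)O)cc1OC
F5 | step 7 | methyl 2-[5-bromo-2-{[3,5-dimethoxy-4-(methoxymethoxy)phenyl]methoxy}-3-methoxyphenyl]-2-oxoacetate | COCOc1c(OC)cc(COc2c(OC)cc(Br)cc2C(=O)C(=O)OC)cc1OC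
F6 | step 7 | methyl 2-[5-bromo-2-{[3,5-dimethoxy-4-(methoxymethoxy)phenyl]methoxy}-3-methoxyphenyl]-2-[2-(4-methylbenzenesulfonyl)hydrazinylidene]acetate | COCOc1c(OC)cc(COc2c(OC)cc(Br)cc2C(=NNS(=O)(=O)c3ccc(C)cc3)C(=O)OC)cc1OC
F7 | step 7 | methyl 2-[5-bromo-2-{[3,5-dimethoxy-4-(methoxymethoxy)phenyl]methoxy}-3-methoxyphenyl]-2-diazoacetate | COCOc1c(OC)cc(COc2c(OC)cc(Br)cc2C(=[N+]=[N-])C(=O)OC)cc1OC
F8 | step 6 | (2R)-6-bromo-3-(hydroxyimino)-2-[3,5-dimethoxy-4-(methoxymethoxy)phenyl]-8-methoxy-2,3-dihydro-4H-chromen-4-one | COc1cc([C@H]2Oc3c(OC)cc(Br)cc3C(=O)C2=NO)cc(OC)c1OCOC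
F9 | step 5 | (E)-1-(5-bromo-2-hydroxy-3-methoxyphenyl)-3-[3,5-dimethoxy-4-(methoxymethoxy)phenyl]prop-2-en-1-one | COCOc1c(OC)cc(/C=C/C(=O)c2cc(Br)cc(OC)c2O)cc1OC
F10 | step 5 | racemic 6-bromo-2-[3,5-dimethoxy-4-(methoxymethoxy)phenyl]-8-methoxy-2,3-dihydro-4H-chromen-4-one | COc1cc(C2Oc3c(OC)cc(Br)cc3C(=O)C2)cc(OC)c1OCOC
F11 | step 5 | (2R,4R)-6-bromo-2-[3,5-dimethoxy-4-(methoxymethoxy)phenyl]-8-methoxy-3,4-dihydro-2H-chromen-4-ol (cis) | COc1cc([C@@H]2Oc3c(OC)cc(Br)cc3[C@H](O)C2)cc(OC)c1OCOC
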